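**Retrosynthetic overview**
1. Target ⇐ axial C‑methylation of the ring‑B ketone of a spiro α‑bromo ketone (C3 carbinol made last).
2. Spiro α‑bromo ketone ⇐ acyclic bromo trienone: one operation closes ring A (C6–C11, bromonium‑initiated, sets C10 and C6) and then ring B (C6–C5, conjugate spirocyclisation onto the vinyl ketone); C2 is settled by equilibration.
3. Acyclic bromo trienone ⇐ vinyl ketone ⇐ (E)‑geranylacetone (α′‑methylenation, then α‑bromination).
4. Ring order: cyclohexene ring A first, cyclohexanone ring B second, both in step 3.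

Assumption: geranylacetone is used as the pure 5E isomer; spiro compounds are numbered C1–C5 in the bromohydrin ring (C1 = CH2 next to the spiro atom on the CHBr side), C6 = spiro atom, C7–C11 in the cyclohexene ring.

**Step 1**
Reactants: 1 (E)‑geranylacetone
Product: 3 (6E)‑7,11‑dimethyldodeca‑1,6,10‑trien‑3‑one, via Mannich base 2 (not isolated)
Conditions: LDA, THF, −78 °C; CH2=NMe2+ I−, −78 → 0 °C; then MeI, rt; aq NaHCO3/CH2Cl2, rt
Reagents that add atoms: Eschenmoser's salt (N,N‑dimethylmethyleneiminium iodide), C=[N+](C)C.[I-]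
Why: The kinetic methyl‑side lithium enolate undergoes Mannich aminomethylation, and quaternisation followed by E1cB (Hofmann‑type) elimination unveils the vinyl ketone; no stereocentre is formed and the 6E alkene is untouched.

**Step 2**
Reactants: 3 (6E)‑7,11‑dimethyldodeca‑1,6,10‑trien‑3‑one
Product: 5 (6E)‑4‑bromo‑7,11‑dimethyldodeca‑1,6,10‑trien‑3‑one (racemic at C4), via silyl dienol ether 4 (not isolated)
Conditions: TMSOTf, Et3N, CH2Cl2, 0 °C; solvent switch; NBS, THF, −78 °C; aq NaHCO3 work‑up
Reagents that add atoms: N‑bromosuccinimide, O=C1CCC(=O)N1Br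
Why: The vinyl ketone can enolise only toward C4, so soft enolisation gives one 2‑silyloxy‑1,3‑diene, and its α‑bromination with NBS (silyl enol ether halogenation) at −78 °C outruns attack on the isolated alkenes; C4 is racemic here and is corrected in step 3.

**Step 3**
Reactants: 5 (6E)‑4‑bromo‑7,11‑dimethyldodeca‑1,6,10‑trien‑3‑one
Product: 8 (2R,6R,10S)‑2,10‑dibromo‑7,11,11‑trimethylspiro[5.5]undec‑7‑en‑3‑one, via monocyclic bromo enone 6 (not isolated), via 2‑epi ketone 7 (not isolated)
Conditions: DBDMH (0.55 equiv), chiral BINOL‑derived thiophosphoramide (10 mol %, antipode giving 10S), PhMe–CH2Cl2, −78 °C; then MeSO3H (2 equiv), HFIP, −40 → 0 °C, same flask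
Reagents that add atoms: 1,3‑dibromo‑5,5‑dimethylhydantoin, CC1(C)C(=O)N(Br)C(=O)N1Br
Why: Proposed new method: the chiral Lewis base–Br+ complex brominates the terminal, most electron‑rich C10=C11 alkene enantioselectively (closest known type: Lewis‑base‑catalysed asymmetric bromonium polyene cyclisation), and the 6E alkene closes C6→C11 through a chair with Br and the C5 side chain both equatorial, which fixes C10 (S) and the cis C10/C1′ relationship; the ketone oxygen then takes H6 through a six‑membered transition state to give tetrasubstituted alkene 6 and an O‑protonated vinyl ketone, whose CH2 terminus (C1 of 5) is attacked by C6 from the face anti to the axial C11 methyl (closest known type: Brønsted/Lewis‑acid alkene–enone conjugate cyclisation, as used to complete partially cyclised polyenes), so the new bond is axial and C6 becomes R, loss of H8 gives the C7=C8 alkene, and acid‑catalysed enolisation converts 7 into the equatorial bromide 8 (an axial Br would be 1,3‑diaxial to C7).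

**Step 4**
Reactants: 8 (2R,6R,10S)‑2,10‑dibromo‑7,11,11‑trimethylspiro[5.5]undec‑7‑en‑3‑one
Product: 9 (2R,3R,6R,10S)‑2,10‑dibromo‑3,7,11,11‑tetramethylspiro[5.5]undec‑7‑en‑3‑ol
Conditions: MAD (3 equiv, from AlMe3 + 2 BHT), PhMe, −78 °C; then MeLi (2.5 equiv), −78 °C; 1 M HCl work‑up
Reagents that add atoms: methyllithium, [Li]C
Why: The bulky aluminium Lewis acid sits on the equatorial side of the carbonyl, so MeLi adds axially (MAD‑mediated amphiphilic carbonyl alkylation) and gives axial CH3 with equatorial OH (3R), trans‑diequatorial to the C2 bromide; −78 °C and the gauche O/Br arrangement suppress enolisation, Li–Br exchange and epoxide closure.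

**Compound list**
1 | (5E)‑6,10‑dimethylundeca‑5,9‑dien‑2‑one (geranylacetone) | CC(=O)CC/C=C(\C)CCC=C(C)C | starting material
2 | (6E)‑1‑(dimethylamino)‑7,11‑dimethyldodeca‑6,10‑dien‑3‑one (Mannich base) | CN(C)CCC(=O)CC/C=C(\C)CCC=C(C)C | intermediate
3 | (6E)‑7,11‑dimethyldodeca‑1,6,10‑trien‑3‑one | C=CC(=O)CC/C=C(\C)CCC=C(C)C | intermediate
4 | (3Z,6E)‑7,11‑dimethyl‑3‑(trimethylsilyloxy)dodeca‑1,3,6,10‑tetraene | C=C/C(O[Si](C)(C)C)=C/C/C=C(\C)CCC=C(C)C | intermediate
5 | (6E)‑4‑bromo‑7,11‑dimethyldodeca‑1,6,10‑trien‑3‑one, racemic at C4 | C=CC(=O)C(Br)C/C=C(\C)CCC=C(C)C | intermediate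
6 | 2‑bromo‑1‑[(5S)‑5‑bromo‑2,6,6‑trimethylcyclohex‑1‑en‑1‑yl]pent‑4‑en‑3‑one, both C2 epimers | C=CC(=O)C(Br)CC1=C(C)CC[C@H](Br)C1(C)C | intermediate
7 | (2S,6R,10S)‑2,10‑dibromo‑7,11,11‑trimethylspiro[5.5]undec‑7‑en‑3‑one (C2 epimer of 8) | CC1=CC[C@H](Br)C(C)(C)[C@@]12CCC(=O)[C@@H](Br)C2 | intermediate
8 | (2R,6R,10S)‑2,10‑dibromo‑7,11,11‑trimethylspiro[5.5]undec‑7‑en‑3‑one (C2–Br equatorial, C1 cis to C10–Br) | CC1=CC[C@H](Br)C(C)(C)[C@@]12CCC(=O)[C@H](Br)C2 | intermediate
9 | (2R,3R,6R,10S)‑2,10‑dibromo‑3,7,11,11‑tetramethylspiro[5.5]undec‑7‑en‑3‑ol | CC1=CC[C@H](Br)C(C)(C)[C@@]12CC[C@@](C)(O)[C@H](Br)C2 | target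

**Total step count:** 4. **Longest linear sequence:** 4.

**Steps most likely to fail**

Step 3 is the weakest: the Br+ transfer may give low ee, and the double ring closure is untested on this substrate. The fallback takes the absolute configuration from a reagent‑controlled epoxidation instead. It sets out from 5. Shi epoxidation (D‑fructose‑derived ketone, Oxone, pH ≈ 8 buffer, 0 °C) of the terminal alkene gives the 10R epoxy bromo dienone F1. Li2NiBr4 in THF opens it at C10 with inversion to the 10S bromohydrin F2. MeSO3H in HFIP then ionises the tertiary alcohol with neighbouring‑bromine participation to a configurationally defined bromonium ion, which runs through the same two ring closures (6, 7) and returns to the route at 8.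

Step 4 is second: MeLi may enolise the α‑bromo ketone or attack from the equatorial side. The fallback builds the methyl group in two stages and sets out from 8. Dimethylsulfonium methylide (Me3S+ I−, KHMDS, THF, −20 °C) transfers CH2 axially to give the spiro‑oxirane F3 (CH2 axial, O equatorial). LiAlH4 in Et2O at −40 °C opens it at the CH2 carbon; the two hindered secondary bromides should react more slowly. This returns to the route at 9.

Step 2 is third: the α‑bromo vinyl ketone 5 may polymerise or lose HBr. The fallback introduces the C2 bromine only after both rings exist and sets out from 3. The step 3 conditions applied to 3 give, through the monocyclic bromo enone F4 (not isolated), the spiro ketone F5, whose ring B is symmetric. A chiral lithium amide (lithium bis(1‑phenylethyl)amide·LiCl, antipode chosen by a pilot run, TMSCl in situ, THF, −100 °C) removes one of the two enantiotopic α‑hydrogens, now diastereotopic through ring A, and gives the silyl enol ether F6. NBS in THF at −78 °C, followed by acid equilibration, returns to the route at 8. This second, reagent‑controlled event also turns any residual 10R material into a separable diastereomer.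

**Further compounds**
F1 | step 3 | (6E)‑4‑bromo‑9‑[(2R)‑3,3‑dimethyloxiran‑2‑yl]‑7‑methylnona‑1,6‑dien‑3‑one | C=CC(=O)C(Br)C/C=C(\C)CC[C@H]1OC1(C)C
F2 | step 3 | (6E,10S)‑4,10‑dibromo‑11‑hydroxy‑7,11‑dimethyldodeca‑1,6‑dien‑3‑one | C=CC(=O)C(Br)C/C=C(\C)CC[C@H](Br)C(C)(C)O
F3 | step 4 | (2R,3S,6R,10S)‑2,10‑dibromo‑7,11,11‑trimethylspiro[5.5]undec‑7‑ene‑3‑spiro‑2′‑oxirane | CC1=CC[C@H](Br)C(C)(C)[C@@]12CC[C@@]3(OC3)[C@H](Br)C2
F4 | step 2 | 1‑[(5S)‑5‑bromo‑2,6,6‑trimethylcyclohex‑1‑en‑1‑yl]pent‑4‑en‑3‑one | C=CC(=O)CCC1=C(C)CC[C@H](Br)C1(C)C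
F5 | step 2 | (10S)‑10‑bromo‑7,11,11‑trimethylspiro[5.5]undec‑7‑en‑3‑one | CC1=CC[C@H](Br)C(C)(C)C12CCC(=O)CC2
F6 | step 2 | (6R,10S)‑10‑bromo‑7,11,11‑trimethyl‑3‑(trimethylsilyloxy)spiro[5.5]undeca‑2,7‑diene | CC1=CC[C@H](Br)C(C)(C)[C@@]12CCC(O[Si](C)(C)C)=CC2
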